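(All runs are calculated with made-up constants; noise was put on by code.)

Right-handed product reads zero in 7 of the 12 earlier readings, and that count carries this problem.

all flasks: left-handed substrate 0.10 M; right-handed substrate 0.10 M

|  | coupling partner | precatalyst | remark | time |
|---|---|---|---|---|
| autumn | 2.7 equiv | 0.2 mol% | run made earlier |  |
| midnight | 4.6 equiv | 0.2 mol% | run made earlier |  |
| spring | 2 equiv | 0.12 mol% | run made earlier |  |
| eta | 2.00 equiv | 0.2 mol% |  | 100 min |
| theta | 3.00 equiv | 0.05 mol% |  | 200 min |

- autumn (time / min: left-handed product / %, right-handed product / %, left-handed substrate / %): 12.0: 3, 2, 47; 25.0: 11, 0, 46; 40.0: 15, 0, 39; 50.0: 25, 4, 34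
- midnight (time / min: left-handed product / %, right-handed product / %, left-handed substrate / %): 6.00: 3, 0, 54; 20.0: 17, 2, 38; 30.0: 30, 0, 31; 50.0: 56, 4, 25
- spring (time / min: left-handed product / %, right-handed product / %, left-handed substrate / %): 4.00: 4, 0, 49; 10.0: 0, 1, 49; 20.0: 2, 0, 46; 50.0: 11, 0, 42

(readings scatter by 2 percentage points)

1. the flask that ends with the higher share of left-handed product in all that became left-handed product or right-handed product, or "neither" when 2 percentage points or less lies between them (eta / theta / neither)
2. share of left-handed product in all that became left-handed product or right-handed product, eta
3. share of left-handed product in all that became left-handed product or right-handed product, theta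

- catalyst is single-handed; left-handed substrate and right-handed substrate are mirror images of each other, charged as a racemate, each of them at the stated concentration

1. Left-handed substrate was 50.0 % of the charge in midnight. Midnight ends with a reading of 56 % left-handed product, more than that share. So right-handed substrate must be feeding it.
2. First way: add up the readings. Left-handed product sums to 177 %, right-handed product to 13.0 %. The share is 93.2 %.
3. Second way: no reading falls below zero. With a scatter of 2 percentage points, a true zero therefore averages about two fifths of the scatter. Over 12 readings that floor is 9.6 points.
4. The two ways part, and the first one cheats: the floor is larger than the 3.4 points that remain.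
5. Divide those remaining points by the left-handed sum. This gives the leak 0.0192, the right-handed product formed per left-handed product. While the two substrates stand equal, it is the inverse of the selectivity factor.
6. The remainder is itself a reading, with a scatter of about 4 points. The pooled runs span 2 equiv to 4.6 equiv of coupling partner, and I assume the leak carries over. My reckoning gives 98.1 % for both eta and theta, so neither.

The forecast says 93 % for eta, 94 % for theta, and neither, on the ground that right-handed product “stays near noise level”. It differs from my share but gives the same verdict.

The flask gives 97.9 % for eta and 98.0 % for theta, so neither.

    coupling partner + catalyst + left-handed substrate → catalyst + left-handed product (k = 110 /M²/s)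
    coupling partner + catalyst + right-handed substrate → catalyst + right-handed product (k = 2.20 /M²/s)
    left-handed substrate ⇌ right-handed substrate (k = 0.00140 /s)
    coupling partner ⇌ dormant form (K = 1.30, k = 1.80 × 10⁻⁴ /s)
    coupling partner + precatalyst → catalyst + spent reagent (k = 1.70 × 10⁻⁴ /M/s)

The two flasks lie 0.100 points apart, and the verdict would need more than 2 points. With the other amounts and the time held, theta stays within 5 points of its share for precatalyst from 0.0063 mol% to 0.4 mol%, as far as was looked. In eta at 100 min, the leak on 32.8 % left-handed product gives 0.630 % right-handed product, and the flask holds 0.688 %. Left until 3.0 h, the same flask holds 48.9 % left-handed product. The leak then gives 0.939 % right-handed product, and that flask holds 1.03 %, a share of 97.9 %.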